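The readings come from a simulation for an exercise, and the scatter is random.

- You start from a small charge: this flask holds 0.2 mol% of free catalyst, half the 0.4 mol% of the oak run, with the same substrate and reagent charges.

| flask | substrate | reagent | free catalyst | remark | time |
|---|---|---|---|---|---|
| oak | 0.15 M | 1.1 equiv | 0.4 mol% | run made earlier |  |
| flask | 0.15 M | 1.10 equiv | 0.2 mol% |  | 20 min |

- oak (time / min: target / %, substrate / %): 1.50: 52.6, 6.2; 3.00: 39.7, 0; 5.00: 34.6, 1.5; 6.00: 35.4, 0.1

(each reading ± 1 percentage point)

- no earlier run changes the charge of free catalyst; that part of a forecast is a guess

1. the moment within 20 min at which there is most target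
2. the amount of target, in percent of the substrate charged, at that time

- In the oak run, target reads 52.6% at 1.50 min, then falls and holds at 34.6% and 35.4%, with substrate nearly gone at 0.1%.
- Call f the plateau share, the part of the converted substrate that stands as target once target stops moving. The late oak readings give f = 35.3%.
- Substrate in the oak run decays at a reading of k = 1.85 min⁻¹. I guess that this rate follows the catalyst, which gives 0.927 min⁻¹ in this flask.
- The 20 min allowed is far longer than the 1.08 min this rate implies, so I expect this flask to end at f, like the oak run.
- The excess of target over its plateau decays in the oak run at a reading of λ = 0.911 min⁻¹. I assume this loss needs no catalyst.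
- That is the crossing. In the oak run, making outran loss by twice, but on my guess the two nearly meet in this flask.
- With equal rates, the peak comes when k times t equals one over (one minus f). My reckoning is therefore 1.67 min and 49.1%.
- The forecast gives 1.8 min and 60%, holding that “halving it doubles the time scale and keeps the peak height”. My peak is lower.
- The flask gives 42.1% at 2.45 min, later and lower than either reckoning.

    reagent + free catalyst ⇌ catalyst intermediate A (K = 2.10 M⁻¹, k = 3900 M⁻¹ s⁻¹)
    catalyst intermediate C ⇌ catalyst intermediate D (K = 0.360, k = 150 s⁻¹)
    catalyst intermediate A → catalyst intermediate B (k = 28.0 s⁻¹)
    substrate + catalyst intermediate B → catalyst intermediate C (k = 170 M⁻¹ s⁻¹)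
    catalyst intermediate D → free catalyst + target (k = 270 s⁻¹)
    target ⇌ isomer of the product (K = 1.80, k = 0.0140 s⁻¹)

- At 1.04 min in this flask, substrate has a half-life of 0.94 min by its reaction with catalyst intermediate B. Target, by its forward step to isomer of the product alone, has a half-life of 0.825 min, which is shorter than that of substrate. This flask ends with 35.7% target at 20.0 min, and the oak readings gave f as 35.3%. The neighbour flask with 0.280 equiv of reagent, the limiting reagent there with 0% left, keeps 72.0% of its substrate and holds 10.0% target at 20.0 min. In that neighbour flask, target is 35.7% of the converted substrate.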